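**Retrosynthetic overview**
- Last bond: the C(=O)–Cα bond of the chalcone, from the unprotected salicylaldehyde (as a catalytic acyl anion equivalent, acyl–Rh–H) and a terminal aryl alkyne by hydroacylation.
- The salicylaldehyde comes from ortho-formylation of the (R)-dihydrobenzofuranol.
- Dihydrofuran ring (left branch): 5-exo opening of an (S)-epoxide by a phenoxide with inversion; the epoxide comes from asymmetric epoxidation of C2-prenylated, bis-SEM-protected resorcinol, itself made by ortho-lithiation and prenylation.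
- Alkyne (right branch): one-carbon homologation of 2,2-dimethyl-2H-chromene-6-carbaldehyde; its pyran ring is formed first, from 4-hydroxybenzaldehyde and prenal.

Assumption: the stereocentre in the SMILES is read as (R) at C2 of the dihydrobenzofuran; SEMCl, the Ohira–Bestmann reagent and the enantiomeric (L-series) Shi ketone are treated as purchasable reagents.

**Route**

Step 1
Reactants: 1 4-hydroxybenzaldehyde; 2 3-methylbut-2-enal (prenal)
Product: 5 2,2-dimethyl-2H-chromene-6-carbaldehyde, via benzodioxaborin 3 (not isolated), via ortho-quinone methide 4 (not isolated)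
Conditions: PhB(OH)2 (1.0 equiv), AcOH (cat.), toluene, reflux, Dean–Stark
Reagents that add atoms: none
Why: Phenylboronic acid-mediated chromenylation: the aryl boronate delivers prenal to the ortho position to give dioxaborin 3, which fragments to ortho-quinone methide 4, and this closes by oxa-6π electrocyclisation to the 2,2-dimethyl-2H-chromene.

Step 2
Reactants: 5 2,2-dimethyl-2H-chromene-6-carbaldehyde
Product: 7 6-ethynyl-2,2-dimethyl-2H-chromene, via diazoalkene 6 (not isolated)
Conditions: Ohira–Bestmann reagent (1.3 equiv), K2CO3 (2 equiv), MeOH, 0 °C → rt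
Reagents that add atoms: Ohira–Bestmann reagent, dimethyl (1-diazo-2-oxopropyl)phosphonate, CC(=O)C(=[N+]=[N-])P(=O)(OC)OC
Why: Seyferth–Gilbert homologation (Ohira–Bestmann variant): methanolysis of the reagent gives the diazomethylphosphonate anion, Horner–Wadsworth–Emmons olefination gives diazoalkene 6, and loss of N2 with a 1,2-hydrogen shift gives the terminal alkyne under conditions the chromene tolerates.

Step 3
Reactants: 8 resorcinol
Product: 9 1,3-bis{[2-(trimethylsilyl)ethoxy]methoxy}benzene
Conditions: NaH (2.4 equiv), SEMCl (2.3 equiv), DMF, 0 °C → rt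
Reagents that add atoms: SEMCl, 2-(trimethylsilyl)ethoxymethyl chloride, C[Si](C)(C)CCOCCl
Why: Williamson-type O-alkylation of both phenoxides; SEM is chosen because it directs ortho-lithiation and is later removed by fluoride instead of acid, which the epoxide would not survive.

Step 4
Reactants: 9 1,3-bis{[2-(trimethylsilyl)ethoxy]methoxy}benzene; 10 prenyl bromide (1-bromo-3-methylbut-2-ene)
Product: 12 2-(3-methylbut-2-en-1-yl)-1,3-bis{[2-(trimethylsilyl)ethoxy]methoxy}benzene, via aryllithium 11 (not isolated)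
Conditions: n-BuLi (1.2 equiv), TMEDA, THF, 0 °C, 1 h; then 10, −78 °C → rt
Reagents that add atoms: none
Why: Directed ortho-metalation: both OCH2O groups direct n-BuLi to C2, and the aryllithium is alkylated by prenyl bromide at its primary carbon (SN2).

Step 5
Reactants: 12 2-(3-methylbut-2-en-1-yl)-1,3-bis{[2-(trimethylsilyl)ethoxy]methoxy}benzene
Product: 13 2-{[(2S)-3,3-dimethyloxiran-2-yl]methyl}-1,3-bis{[2-(trimethylsilyl)ethoxy]methoxy}benzene
Conditions: ent-Shi ketone (L-fructose-derived, from L-sorbose, 30 mol%), Oxone, K2CO3, Bu4NHSO4 (cat.), MeCN/DMM–aq. Na2B4O7/Na2EDTA buffer (pH 10.5), 0 °C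
Reagents that add atoms: Oxone (potassium peroxymonosulfate), [K+].[O-]S(=O)(=O)OO
Why: Shi asymmetric epoxidation: the chiral dioxirane epoxidises the trisubstituted alkene through the spiro transition state; the D-fructose ketone gives the (R)-epoxide of ArCH2–CH=CMe2 alkenes, so its enantiomer sets the (S)-epoxide.

Step 6
Reactants: 13 2-{[(2S)-3,3-dimethyloxiran-2-yl]methyl}-1,3-bis{[2-(trimethylsilyl)ethoxy]methoxy}benzene
Product: 15 (2R)-2-(2-hydroxypropan-2-yl)-2,3-dihydro-1-benzofuran-4-ol, via epoxy resorcinol 14 (not isolated)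
Conditions: TBAF (6 equiv), ethylenediamine (3 equiv), THF/DMPU, 65 °C; aq. NH4Cl
Reagents that add atoms: none
Why: Fluoride removes both SEM groups by β-silyl fragmentation, and either of the two equivalent phenoxides opens the epoxide 5-exo-tet at the secondary carbon with inversion, turning the (S)-epoxide carbon into the (R)-configured C2; ethylenediamine traps the released formaldehyde.

Step 7
Reactants: 15 (2R)-2-(2-hydroxypropan-2-yl)-2,3-dihydro-1-benzofuran-4-ol
Product: 17 (2R)-4-hydroxy-2-(2-hydroxypropan-2-yl)-2,3-dihydro-1-benzofuran-5-carbaldehyde, via salicyl alcohol 16 (not isolated)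
Conditions: MgCl2 (anhydrous, 3 equiv), Et3N (4 equiv), (CH2O)n (6 equiv), MeCN, reflux; 1 M HCl work-up
Reagents that add atoms: paraformaldehyde (as formaldehyde), C=O
Why: Casnati–Skattebøl ortho-formylation: the magnesium phenoxide delivers formaldehyde only to the one free ortho position (C5), and salicyl alcohol 16 is oxidised in the flask by hydride transfer to a second formaldehyde; the stereocentre is not involved.

Step 8
Reactants: 17 (2R)-4-hydroxy-2-(2-hydroxypropan-2-yl)-2,3-dihydro-1-benzofuran-5-carbaldehyde; 7 6-ethynyl-2,2-dimethyl-2H-chromene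
Product: 18 (2E)-3-(2,2-dimethyl-2H-chromen-6-yl)-1-[(2R)-4-hydroxy-2-(2-hydroxypropan-2-yl)-2,3-dihydro-1-benzofuran-5-yl]prop-2-en-1-one
Conditions: [Rh(cod)Cl]2 (2.5 mol%), dppf (5 mol%), Na2CO3 (10 mol%), toluene, 110 °C, slow addition of 7 (1.5 equiv)
Reagents that add atoms: none
Why: Chelation-assisted Rh(I)-catalysed alkyne hydroacylation of a salicylaldehyde: the phenoxide-bound rhodium inserts into the formyl C–H of 17 to give an acyl–Rh(III) hydride, a catalytic acyl anion equivalent in which the normally electrophilic formyl carbon acts as the donor, and this adds syn across the alkyne with the acyl group going to the unhindered terminal carbon, giving the (E)-enone with the chelating OH as the 2'-OH of the target and the stereocentre untouched.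

**Compound list**

1 | 4-hydroxybenzaldehyde | O=Cc1ccc(O)cc1 | starting material
2 | 3-methylbut-2-enal (prenal) | CC(C)=CC=O | starting material
3 | 4-(2-methylprop-1-en-1-yl)-2-phenyl-4H-1,3,2-benzodioxaborinine-6-carbaldehyde (racemic) | CC(C)=CC1OB(c2ccccc2)Oc2ccc(C=O)cc12 | intermediate
4 | (Z)-3-(3-methylbut-2-en-1-ylidene)-4-oxocyclohexa-1,5-diene-1-carbaldehyde | CC(C)=C/C=C1\C(=O)C=CC(C=O)=C1 | intermediate
5 | 2,2-dimethyl-2H-chromene-6-carbaldehyde | CC1(C)C=Cc2cc(C=O)ccc2O1 | intermediate
6 | 6-(2-diazoethenyl)-2,2-dimethyl-2H-chromene | [N-]=[N+]=C=Cc1ccc2OC(C)(C)C=Cc2c1 | intermediate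
7 | 6-ethynyl-2,2-dimethyl-2H-chromene | C#Cc1ccc2OC(C)(C)C=Cc2c1 | intermediate
8 | resorcinol (benzene-1,3-diol) | Oc1cccc(O)c1 | starting material
9 | 1,3-bis{[2-(trimethylsilyl)ethoxy]methoxy}benzene | C[Si](C)(C)CCOCOc1cccc(OCOCC[Si](C)(C)C)c1 | intermediate
10 | prenyl bromide (1-bromo-3-methylbut-2-ene) | CC(C)=CCBr | starting material
11 | 2-lithio-1,3-bis{[2-(trimethylsilyl)ethoxy]methoxy}benzene | [Li]c1c(OCOCC[Si](C)(C)C)cccc1OCOCC[Si](C)(C)C | intermediate
12 | 2-(3-methylbut-2-en-1-yl)-1,3-bis{[2-(trimethylsilyl)ethoxy]methoxy}benzene | CC(C)=CCc1c(OCOCC[Si](C)(C)C)cccc1OCOCC[Si](C)(C)C | intermediate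
13 | 2-{[(2S)-3,3-dimethyloxiran-2-yl]methyl}-1,3-bis{[2-(trimethylsilyl)ethoxy]methoxy}benzene | CC1(C)O[C@H]1Cc1c(OCOCC[Si](C)(C)C)cccc1OCOCC[Si](C)(C)C | intermediate
14 | 2-{[(2S)-3,3-dimethyloxiran-2-yl]methyl}benzene-1,3-diol (present as phenoxide) | CC1(C)O[C@H]1Cc1c(O)cccc1O | intermediate
15 | (2R)-2-(2-hydroxypropan-2-yl)-2,3-dihydro-1-benzofuran-4-ol | CC(C)(O)[C@H]1Cc2c(O)cccc2O1 | intermediate
16 | (2R)-5-(hydroxymethyl)-2-(2-hydroxypropan-2-yl)-2,3-dihydro-1-benzofuran-4-ol | CC(C)(O)[C@H]1Cc2c(O)c(CO)ccc2O1 | intermediate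
17 | (2R)-4-hydroxy-2-(2-hydroxypropan-2-yl)-2,3-dihydro-1-benzofuran-5-carbaldehyde | CC(C)(O)[C@H]1Cc2c(O)c(C=O)ccc2O1 | intermediate
18 | (2E)-3-(2,2-dimethyl-2H-chromen-6-yl)-1-[(2R)-4-hydroxy-2-(2-hydroxypropan-2-yl)-2,3-dihydro-1-benzofuran-5-yl]prop-2-en-1-one | CC1(C)C=Cc2cc(/C=C/C(=O)c3ccc4c(c3O)C[C@H](C(C)(C)O)O4)ccc2O1 | target

**Totals**
Total step count: 8. Longest linear sequence: 6 steps (steps 3–8, resorcinol to target); steps 1–2 form the second branch.

**Steps most likely to fail, with fallbacks**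

Step 8. Hydroacylation of alkynes with salicylaldehydes under Rh/dppf/Na2CO3 is known, but linear selectivity with a terminal aryl acetylene is not secured. The branched α-aryl enone, alkyne oligomers or oxa-Michael closure to the flavanone may compete. The fallback sets out from 7 and 17 and comes back at 18; it fixes the regiochemistry by polarity and uses an explicit Breslow acyl anion. Alkyne 7 is converted by Pd(0)-catalysed Markovnikov hydrosulfonylation (PhSO2Na, AcOH, Pd(PPh3)4, THF) into 2,2-dimethyl-6-[1-(phenylsulfonyl)ethenyl]-2H-chromene F1. Aldehyde 17 is then added to F1 in a Stetter reaction (thiazolium precatalyst, DBU, THF/EtOH, 60 °C), the acyl anion attacking the CH2 terminus. This gives 3-(2,2-dimethyl-2H-chromen-6-yl)-1-[(2R)-4-hydroxy-2-(2-hydroxypropan-2-yl)-2,3-dihydro-1-benzofuran-5-yl]-3-(phenylsulfonyl)propan-1-one F2 as a mixture of C3 epimers. Excess DBU then expels benzenesulfinate (E1cB) to give the (E)-enone 18.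

Step 6. Aryl SEM ethers can be slow to cleave with fluoride, and the electron-rich phenoxide may be hydroxymethylated by formaldehyde despite the scavenger. The fallback sets out from 12 and comes back at 15; it changes the protecting group before the epoxide is made. HCl/MeOH at rt removes both SEM groups to give 2-(3-methylbut-2-en-1-yl)benzene-1,3-diol F3. TBSCl/imidazole in DMF gives 1,3-bis[(tert-butyldimethylsilyl)oxy]-2-(3-methylbut-2-en-1-yl)benzene F4. The same ent-Shi epoxidation gives 1,3-bis[(tert-butyldimethylsilyl)oxy]-2-{[(2S)-3,3-dimethyloxiran-2-yl]methyl}benzene F5. TBAF in THF at 0 °C then frees the phenoxide, which closes 5-exo with inversion to 15 without any formaldehyde being formed.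

Step 1. The electron-poor phenol 1 may react sluggishly in the boronic acid chromenylation, and prenal may self-condense. The fallback sets out from 1 and comes back at 5. O-Alkylation with 3-chloro-3-methylbut-1-yne (K2CO3, KI, CuI cat., acetone, reflux) gives 4-[(2-methylbut-3-yn-2-yl)oxy]benzaldehyde F6. Heating F6 in N,N-diethylaniline at 190 °C brings about the aryl propargyl Claisen rearrangement, [1,5]-hydrogen shift and oxa-6π closure to 5.

**Further compounds**

F1 | step 8 | 2,2-dimethyl-6-[1-(phenylsulfonyl)ethenyl]-2H-chromene | C=C(c1ccc2OC(C)(C)C=Cc2c1)S(=O)(=O)c1ccccc1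
F2 | step 8 | 3-(2,2-dimethyl-2H-chromen-6-yl)-1-[(2R)-4-hydroxy-2-(2-hydroxypropan-2-yl)-2,3-dihydro-1-benzofuran-5-yl]-3-(phenylsulfonyl)propan-1-one (C3 epimers) | CC(C)(O)[C@H]1Cc2c(O)c(C(=O)CC(c3ccc4OC(C)(C)C=Cc4c3)S(=O)(=O)c3ccccc3)ccc2O1
F3 | step 6 | 2-(3-methylbut-2-en-1-yl)benzene-1,3-diol | CC(C)=CCc1c(O)cccc1O
F4 | step 6 | 1,3-bis[(tert-butyldimethylsilyl)oxy]-2-(3-methylbut-2-en-1-yl)benzene | CC(C)=CCc1c(O[Si](C)(C)C(C)(C)C)cccc1O[Si](C)(C)C(C)(C)C
F5 | step 6 | 1,3-bis[(tert-butyldimethylsilyl)oxy]-2-{[(2S)-3,3-dimethyloxiran-2-yl]methyl}benzene | CC1(C)O[C@H]1Cc1c(O[Si](C)(C)C(C)(C)C)cccc1O[Si](C)(C)C(C)(C)C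
F6 | step 1 | 4-[(2-methylbut-3-yn-2-yl)oxy]benzaldehyde | CC(C)(C#C)Oc1ccc(C=O)cc1
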